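(All runs were generated by integration with made-up constants; the scatter is artificial.)

The 3 questions below ask for one share of D in 2 flasks and for the trend between those flasks.

| setting | ash | larch | dusk | midnight |
|---|---|---|---|---|
| D | 0.62 M | 0.62 M | 0.62 M | 0.62 M |
| Z | 0.589 M | 0.589 M | 0.589 M | 0.589 M |
| J | 0.88 M | 1.5 M | 0.740 M | 0.970 M |
| remark | run made earlier | run made earlier |  |  |
| time |  |  | 2.5 h | 2.5 h |

- ash (time / min: D / %, Q / %): 8.00: 75.0, 4.8; 20.0: 55.7, 12.6; 40.0: 41.2, 23.6; 60.0: 40.6, 28.4; 80.0: 37.1, 33.5; 120: 36.0, 38.7
- larch (time / min: D / %, Q / %): 8.00: 75.5, 3.2; 20.0: 57.6, 13.4; 40.0: 42.3, 22.4; 60.0: 41.8, 30.1; 80.0: 39.2, 34.1; 120: 40.0, 39.5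

(scatter of a reading: 1 percentage point)

1. part of the D that has reacted at the end, dusk
2. part of the D that has reacted at the end, midnight
3. what raising the concentration of J from its lowest to its highest value here does to the part of the D that has reacted (changes below 5 percentage points count as none) (it falls / it rises / no change)

- amounts and yields of X count E too
- the numbers in the tables scatter by 1 percentage point (one standard deviation)
- reactions considered so far: D + Z -> L + X; D + X <-> E; J + X -> G; Z + L -> Q + X
- what has gone from D into another species counts as reacted, even if it can come back

In each flask D and Z give L and X, Z and L give Q and X, D holds X reversibly as E, and J takes X away as G.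

1. The charges. Z is charged in a smaller amount than D, which makes it the limiting reagent. Each L has taken one Z and each Q has taken 2, so in shares of the D charged, L + 2 Q is the Z used. That share cannot pass the Z ceiling, c(Z) charged over c(D) charged, 95.0%. Since reacted D is L + Q + E, it follows that reacted D = Z used − Q + E.

2. Time. By hand, the 30.0 min beyond the last reading of ash and larch should add little to the reacted share if D has stopped falling by then. In ash, D moves from 37.1% to 36.0% over the last interval, and in larch from 39.2% to 40.0%, about the scatter of 1 percentage point. As an approximation, the reckoning here therefore takes c(Z) as near enough zero at 120 min and carries the last readings on to 2.5 h.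

3. J. By hand, more J takes more X, so less E stands and less D counts as reacted. The balance reads E as 7.70% in ash and 4.50% in larch, a lower limit in each case, since any Z left would raise it. E times c(J) then gives 0.0678 M and 0.0675 M, close readings, so E is scaled as one over c(J).

4. The sum. With Q at 39.1%, the mean of the last readings, and the mean product 0.0676 M, dusk comes to 65.0% and midnight to 62.9%. That gap of 2.1 points is smaller than the 5 points that counts.

The forecast gives 65% (61% to 69%) for dusk, 63% (59% to 67%) for midnight, and no change, on the ground that “J acts only through the modest E share”.

The flask gives 65.3% for dusk and 63.0% for midnight, so no change, with a change of −2.3 points.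

    D + Z → L + X (k = 0.0427 /M/min)
    D + X ⇌ E, settled at all times (K = 2.40 /M)
    J + X → G (k = 0.0248 /M/min)
    Z + L → Q + X (k = 0.120 /M/min)

In midnight at 2.5 h, 3.3% of the Z is left, beside Q at 38.6% and E at 9.77%, and the balance gives 63.0% reacted. The neighbouring flask is the same as midnight, but read at 1.0 h. It still has 21.8% of its Z, with Q at 29.1% and E at 16.7%, so its balance gives 61.9%. That neighbouring flask has 38.2% of its D left, which puts 61.8% as reacted.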